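The plan cuts the tetrahydrofuran (O1, C2, C3, C4, C5) at O1–C2 and C3–C4. C3 carries the carbinol carbon C7' of ring B; at the ketone level this makes O1–C2 the product of an alkoxide conjugate addition and C3–C4 the product of an enolate allylic alkylation. A single palladium-catalysed (3+2) annulation of racemic 2-vinyloxirane with the ring B aryl vinyl ketone therefore closes the ring and sets C3 and C4 (trans) under ligand control. The precursor is the O-benzyl 4-hydroxy-3-methoxyphenyl vinyl ketone. Later the C4 vinyl group is cut down to a CH2 handle for coupling with ring A, and C7' is set by catalyst-controlled reduction.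

Key step: step 3

Locants: ring A is the aryl ring of the benzyl arm on C4, ring B that of the carbinol arm on C3, and C7' is the carbinol carbon; the target is the (3R,4R,7'R) isomer with trans ring substituents.

Assumption: the sense of induction of the chiral ligand in step 3 is written by analogy with its behaviour toward the same π-allyl unit; if a pilot run gives the 4S series, the antipodal ligand is taken and nothing else changes.

Step 1
Reactants: 1 4-(benzyloxy)-3-methoxybenzaldehyde
Product: 2 rac-1-[4-(benzyloxy)-3-methoxyphenyl]prop-2-en-1-ol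
Conditions: CH2=CHMgBr (1.2 equiv), THF, −78 to 0 °C; aq. NH4Cl
Reagents that add atoms: vinylmagnesium bromide, C=C[Mg]Br
Why: Grignard 1,2-addition of a vinyl nucleophile to an aromatic aldehyde is fast and clean at low temperature, the aryl ethers are inert, and the racemic carbinol centre is erased in step 2.

Step 2
Reactants: 2 rac-1-[4-(benzyloxy)-3-methoxyphenyl]prop-2-en-1-ol
Product: 3 1-[4-(benzyloxy)-3-methoxyphenyl]prop-2-en-1-one
Conditions: activated MnO2 (10 equiv), CH2Cl2, rt; filtered through Celite, concentrated cold, used at once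
Reagents that add atoms: none
Why: MnO2 oxidation of an alcohol that is both benzylic and allylic is selective under neutral heterogeneous conditions, so the polymerisation-prone aryl vinyl ketone should be obtained by filtration alone.

Step 3
Reactants: 3 1-[4-(benzyloxy)-3-methoxyphenyl]prop-2-en-1-one; 4 rac-2-vinyloxirane
Product: 5 [4-(benzyloxy)-3-methoxyphenyl][(3R,4R)-4-vinyltetrahydrofuran-3-yl]methanone
Conditions: Pd2(dba)3·CHCl3 (2.5 mol%), (R,R)-DACH-naphthyl Trost ligand, i.e. N,N'-[(1R,2R)-cyclohexane-1,2-diyl]bis[2-(diphenylphosphanyl)naphthalene-1-carboxamide] (7.5 mol%), CH2Cl2, 0 °C to rt, 4 (2 equiv) added slowly; then DBU (10 mol%), rt, if a cis fraction remains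
Reagents that add atoms: none
Why: Zerovalent palladium ionises 4 to a zwitterionic alkoxide/π-allylpalladium species whose diastereomeric forms, arising from the two epoxide enantiomers, interconvert by η3–η1–η3 isomerisation faster than they are consumed; the alkoxide adds reversibly to the unsubstituted β-carbon of 3 (oxa-Michael, O1–C2) and the aryl ketone enolate so formed alkylates the allyl carbon next to the CH2O group (C3–C4), releasing the catalyst. The closest known reaction type is the palladium-catalysed formal (3+2) cycloaddition of vinyl epoxides with Michael acceptors, enones included, run as a dynamic kinetic asymmetric transformation. The tetrahydrofuran closes by a 5-exo allylic alkylation that leaves the remaining double bond outside the ring as the C4 vinyl group. C4 is set by the chiral ligand, which selects the π-allyl diastereomer and face that cyclise, whereas C3, α to the ketone, is under thermodynamic control and should settle trans to the vinyl group (catalytic DBU completes the equilibration). The step needs five-ring over seven-ring closure, carbon over oxygen alkylation and one sense at C4: attack at the inner allyl carbon is the only five-membered option for the tethered enolate, the aryl-conjugated enolate is a soft carbon nucleophile, the absence of a β-substituent in 3 keeps the conjugate addition fast and creates no further stereocentre, and the benzyl ether, unlike an acyl or silyl group on this acidic phenol, cannot be transferred to the alkoxide.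

Step 4
Reactants: 5 [4-(benzyloxy)-3-methoxyphenyl][(3R,4R)-4-vinyltetrahydrofuran-3-yl]methanone
Product: 6 (R)-[4-(benzyloxy)-3-methoxyphenyl][(3R,4R)-4-vinyltetrahydrofuran-3-yl]methanol
Conditions: 2-methyl-CBS-oxazaborolidine (20 mol%) of the handedness that delivers 7'R, catecholborane (1.8 equiv), toluene, −78 to −20 °C; MeOH quench, aq. NaOH wash
Reagents that add atoms: none
Why: Corey–Bakshi–Shibata reduction, in which the oxazaborolidine binds the ketone with the aryl group as the larger substituent and delivers hydride to the Si face to give the 7'R carbinol, while catecholborane as hydride source does not hydroborate the vinyl group and the non-basic medium leaves C3 untouched.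

Step 5
Reactants: 6 (R)-[4-(benzyloxy)-3-methoxyphenyl][(3R,4R)-4-vinyltetrahydrofuran-3-yl]methanol
Product: 7 tert-butyl{(R)-[4-(benzyloxy)-3-methoxyphenyl][(3R,4R)-4-vinyltetrahydrofuran-3-yl]methoxy}dimethylsilane
Conditions: TBSOTf (1.3 equiv), 2,6-lutidine (2 equiv), CH2Cl2, −78 to 0 °C
Reagents that add atoms: tert-butyldimethylsilyl trifluoromethanesulfonate, CC(C)(C)[Si](C)(C)OS(=O)(=O)C(F)(F)F
Why: Silylation of a hindered secondary alcohol with a silyl triflate and a hindered pyridine base is fast at low temperature and masks the benzylic hydroxyl for the organometallic steps without touching the C7'–O bond.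

Step 6
Reactants: 7 tert-butyl{(R)-[4-(benzyloxy)-3-methoxyphenyl][(3R,4R)-4-vinyltetrahydrofuran-3-yl]methoxy}dimethylsilane
Product: 9 [(3S,4R)-4-{(R)-[4-(benzyloxy)-3-methoxyphenyl][(tert-butyldimethylsilyl)oxy]methyl}tetrahydrofuran-3-yl]methanol, via tetrahydrofuran-3-carbaldehyde 8 (not isolated)
Conditions: K2OsO4·2H2O (2 mol%), NaIO4 (4 equiv), 2,6-lutidine (2 equiv), 1,4-dioxane/H2O, rt; extractive work-up, crude 8 taken on; then NaBH4 (2 equiv), MeOH, 0 °C
Reagents that add atoms: sodium periodate, [Na+].[O-]I(=O)(=O)=O (terminal oxygen source); potassium osmate dihydrate, O.O.[K+].[K+].[O-][Os](=O)(=O)[O-] (catalytic carrier of that oxygen)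
Why: Lemieux–Johnson oxidative cleavage (catalytic dihydroxylation followed by periodate glycol cleavage, buffered with 2,6-lutidine) is selective for the terminal alkene over the electron-rich arene, and immediate borohydride reduction of the crude aldehyde secures the primary alcohol before the C4 centre α to the aldehyde can epimerise (the change of descriptor at that carbon is only a change of CIP priorities).

Step 7
Reactants: 9 [(3S,4R)-4-{(R)-[4-(benzyloxy)-3-methoxyphenyl][(tert-butyldimethylsilyl)oxy]methyl}tetrahydrofuran-3-yl]methanol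
Product: 10 tert-butyl{(R)-[4-(benzyloxy)-3-methoxyphenyl][(3R,4R)-4-(iodomethyl)tetrahydrofuran-3-yl]methoxy}dimethylsilane
Conditions: PPh3 (1.5 equiv), imidazole (2 equiv), I2 (1.4 equiv), CH2Cl2, 0 °C to rt
Reagents that add atoms: iodine, II
Why: Appel-type iodination converts the unhindered primary alcohol into the iodide by SN2 displacement of an oxyphosphonium ion, the silyl ether is stable to the buffered conditions, and the trans ring substituents keep the C7' oxygen from participating.

Step 8
Reactants: 11 4-bromo-2-methoxyphenol
Product: 12 1-(benzyloxy)-4-bromo-2-methoxybenzene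
Conditions: BnBr (1.1 equiv), K2CO3 (1.5 equiv), acetone, reflux
Reagents that add atoms: benzyl bromide, BrCc1ccccc1
Why: Williamson ether synthesis on a phenol is routine and gives ring A the same protecting group as ring B, so that both are removed together in the last step.

Step 9
Reactants: 10 tert-butyl{(R)-[4-(benzyloxy)-3-methoxyphenyl][(3R,4R)-4-(iodomethyl)tetrahydrofuran-3-yl]methoxy}dimethylsilane; 12 1-(benzyloxy)-4-bromo-2-methoxybenzene
Product: 14 tert-butyl{(R)-[4-(benzyloxy)-3-methoxyphenyl][(3R,4R)-4-[4-(benzyloxy)-3-methoxybenzyl]tetrahydrofuran-3-yl]methoxy}dimethylsilane, via alkylzinc iodide 13 (not isolated)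
Conditions: Zn dust (3 equiv, activated with cat. I2), DMF, rt; then 12 (1.2 equiv), Pd2(dba)3 (2.5 mol%), SPhos (10 mol%), DMF, rt to 50 °C
Reagents that add atoms: none
Why: Negishi coupling, in which zinc inserts into the primary C–I bond to give an alkylzinc iodide that tolerates silyl and benzyl ethers and has no leaving group β to zinc, and a zerovalent palladium/SPhos catalyst couples it with the electron-rich aryl bromide faster than β-hydride elimination, with no stereocentre involved.

Step 10
Reactants: 14 tert-butyl{(R)-[4-(benzyloxy)-3-methoxyphenyl][(3R,4R)-4-[4-(benzyloxy)-3-methoxybenzyl]tetrahydrofuran-3-yl]methoxy}dimethylsilane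
Product: 15 (R)-[4-(benzyloxy)-3-methoxyphenyl][(3R,4R)-4-[4-(benzyloxy)-3-methoxybenzyl]tetrahydrofuran-3-yl]methanol
Conditions: Bu4NF (1.5 equiv), THF, 0 °C to rt
Reagents that add atoms: none
Why: Fluoride-mediated desilylation, driven by the strong Si–F bond, frees the secondary alcohol without breaking the C7'–O bond and leaves the benzyl ethers untouched, so no phenoxide is present that could expel the benzylic oxygen.

Step 11
Reactants: 15 (R)-[4-(benzyloxy)-3-methoxyphenyl][(3R,4R)-4-[4-(benzyloxy)-3-methoxybenzyl]tetrahydrofuran-3-yl]methanol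
Product: 16 (R)-(4-hydroxy-3-methoxyphenyl)[(3R,4R)-4-(4-hydroxy-3-methoxybenzyl)tetrahydrofuran-3-yl]methanol
Conditions: H2 (1 atm), 10% Pd/C, EtOAc/EtOH, rt; stopped as soon as both benzyl ethers are consumed
Reagents that add atoms: none
Why: Catalytic hydrogenolysis of aryl benzyl ethers over Pd/C under neutral conditions is faster than hydrogenolysis of a secondary benzylic C–OH bond, so a monitored reaction should free both phenols and keep the C7' hydroxyl and all three stereocentres.

Compound list
1 | 4-(benzyloxy)-3-methoxybenzaldehyde (O-benzylvanillin) | COc1cc(C=O)ccc1OCc1ccccc1 | starting material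
2 | rac-1-[4-(benzyloxy)-3-methoxyphenyl]prop-2-en-1-ol | C=CC(O)c1ccc(OCc2ccccc2)c(OC)c1 | intermediate
3 | 1-[4-(benzyloxy)-3-methoxyphenyl]prop-2-en-1-one | C=CC(=O)c1ccc(OCc2ccccc2)c(OC)c1 | intermediate
4 | rac-2-vinyloxirane | C=CC1CO1 | starting material
5 | [4-(benzyloxy)-3-methoxyphenyl][(3R,4R)-4-vinyltetrahydrofuran-3-yl]methanone (trans) | C=C[C@H]1COC[C@@H]1C(=O)c1ccc(OCc2ccccc2)c(OC)c1 | intermediate
6 | (R)-[4-(benzyloxy)-3-methoxyphenyl][(3R,4R)-4-vinyltetrahydrofuran-3-yl]methanol | C=C[C@H]1COC[C@@H]1[C@@H](O)c1ccc(OCc2ccccc2)c(OC)c1 | intermediate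
7 | tert-butyl{(R)-[4-(benzyloxy)-3-methoxyphenyl][(3R,4R)-4-vinyltetrahydrofuran-3-yl]methoxy}dimethylsilane | C=C[C@H]1COC[C@@H]1[C@@H](O[Si](C)(C)C(C)(C)C)c1ccc(OCc2ccccc2)c(OC)c1 | intermediate
8 | (3R,4R)-4-{(R)-[4-(benzyloxy)-3-methoxyphenyl][(tert-butyldimethylsilyl)oxy]methyl}tetrahydrofuran-3-carbaldehyde | O=C[C@H]1COC[C@@H]1[C@@H](O[Si](C)(C)C(C)(C)C)c1ccc(OCc2ccccc2)c(OC)c1 | intermediate
9 | [(3S,4R)-4-{(R)-[4-(benzyloxy)-3-methoxyphenyl][(tert-butyldimethylsilyl)oxy]methyl}tetrahydrofuran-3-yl]methanol | OC[C@H]1COC[C@@H]1[C@@H](O[Si](C)(C)C(C)(C)C)c1ccc(OCc2ccccc2)c(OC)c1 | intermediate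
10 | tert-butyl{(R)-[4-(benzyloxy)-3-methoxyphenyl][(3R,4R)-4-(iodomethyl)tetrahydrofuran-3-yl]methoxy}dimethylsilane | IC[C@H]1COC[C@@H]1[C@@H](O[Si](C)(C)C(C)(C)C)c1ccc(OCc2ccccc2)c(OC)c1 | intermediate
11 | 4-bromo-2-methoxyphenol | COc1cc(Br)ccc1O | starting material
12 | 1-(benzyloxy)-4-bromo-2-methoxybenzene | COc1cc(Br)ccc1OCc1ccccc1 | intermediate
13 | {[(3R,4R)-4-{(R)-[4-(benzyloxy)-3-methoxyphenyl][(tert-butyldimethylsilyl)oxy]methyl}tetrahydrofuran-3-yl]methyl}zinc iodide | I[Zn]C[C@H]1COC[C@@H]1[C@@H](O[Si](C)(C)C(C)(C)C)c1ccc(OCc2ccccc2)c(OC)c1 | intermediate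
14 | tert-butyl{(R)-[4-(benzyloxy)-3-methoxyphenyl][(3R,4R)-4-[4-(benzyloxy)-3-methoxybenzyl]tetrahydrofuran-3-yl]methoxy}dimethylsilane | COc1cc(C[C@H]2COC[C@@H]2[C@@H](O[Si](C)(C)C(C)(C)C)c2ccc(OCc3ccccc3)c(OC)c2)ccc1OCc1ccccc1 | intermediate
15 | (R)-[4-(benzyloxy)-3-methoxyphenyl][(3R,4R)-4-[4-(benzyloxy)-3-methoxybenzyl]tetrahydrofuran-3-yl]methanol | COc1cc(C[C@H]2COC[C@@H]2[C@@H](O)c2ccc(OCc3ccccc3)c(OC)c2)ccc1OCc1ccccc1 | intermediate
16 | (R)-(4-hydroxy-3-methoxyphenyl)[(3R,4R)-4-(4-hydroxy-3-methoxybenzyl)tetrahydrofuran-3-yl]methanol (CNP0234428.1) | COc1cc(C[C@H]2COC[C@@H]2[C@@H](O)c2ccc(O)c(OC)c2)ccc1O | target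

Total step count: 11. Longest linear sequence: 10 steps (steps 1–7 and 9–11, from 1 to 16); step 8 is a one-step side branch.

Steps most likely to fail

Step 3. What may go wrong: anionic oligomerisation of the vinyl ketone or palladium-mediated isomerisation of the epoxide may outrun the conjugate addition/alkylation relay, or the ligand may discriminate poorly between the faces of the allyl unit. The fallback sets out from 3 and returns at 5, and makes the two ring bonds one after the other. Phosphine-catalysed oxa-Michael addition of excess (Z)-but-2-ene-1,4-diol to 3 (PBu3 cat., THF, rt) should give 1-[4-(benzyloxy)-3-methoxyphenyl]-3-{[(2Z)-4-hydroxybut-2-en-1-yl]oxy}propan-1-one F1, in which O1–C2 already exists. Methyl chloroformate and pyridine (CH2Cl2, 0 °C) convert it into (2Z)-4-{3-[4-(benzyloxy)-3-methoxyphenyl]-3-oxopropoxy}but-2-en-1-yl methyl carbonate F2. An intramolecular Tsuji–Trost allylic alkylation (Pd2(dba)3·CHCl3, the same chiral ligand, THF, rt) then forms C3–C4 by 5-exo closure and should deliver 5; the ketone α-carbon is engaged by the methoxide released on ionisation or by pyrrolidine as enamine co-catalyst. C4 is again ligand-controlled and C3 again settles trans.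

Step 4. What may go wrong: poor facial selectivity at the carbonyl, because the α-branched ring carbon competes with the aryl group for the role of the larger substituent and the resident C3 centre may oppose the catalyst. The fallback sets out from 5 and returns at 6, and replaces asymmetric induction by separation and recycling. Unselective hydride reduction (NaBH4, MeOH, 0 °C) is followed by chromatographic separation of the C7' epimers; 6 is carried on, and the unwanted (S)-[4-(benzyloxy)-3-methoxyphenyl][(3R,4R)-4-vinyltetrahydrofuran-3-yl]methanol F3 is oxidised back to 5 with MnO2 in CH2Cl2 for another pass.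

Step 9. What may go wrong: sluggish zinc insertion, protonolysis of the alkylzinc, or β-hydride elimination competing with reductive elimination on the electron-rich aryl partner. The fallback sets out from 10 and 12 and returns at 14, with the polarity of the coupling reversed. Bromide 12 is converted with Mg turnings in THF into [4-(benzyloxy)-3-methoxyphenyl]magnesium bromide F4, which is added slowly to iodide 10 in the presence of Fe(acac)3 (5 mol%) and TMEDA (THF, 0 °C). This iron-catalysed Kumada-type aryl–alkyl coupling reacts only at the exocyclic CH2, tolerates silyl and benzyl ethers, touches no stereocentre and should give 14.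

Further compounds
F1 | step 3 | 1-[4-(benzyloxy)-3-methoxyphenyl]-3-{[(2Z)-4-hydroxybut-2-en-1-yl]oxy}propan-1-one | OC/C=C\COCCC(=O)c1ccc(OCc2ccccc2)c(OC)c1
F2 | step 3 | (2Z)-4-{3-[4-(benzyloxy)-3-methoxyphenyl]-3-oxopropoxy}but-2-en-1-yl methyl carbonate | COC(=O)OC/C=C\COCCC(=O)c1ccc(OCc2ccccc2)c(OC)c1
F3 | step 4 | (S)-[4-(benzyloxy)-3-methoxyphenyl][(3R,4R)-4-vinyltetrahydrofuran-3-yl]methanol | C=C[C@H]1COC[C@@H]1[C@H](O)c1ccc(OCc2ccccc2)c(OC)c1
F4 | step 9 | [4-(benzyloxy)-3-methoxyphenyl]magnesium bromide | COc1cc([Mg]Br)ccc1OCc1ccccc1
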